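**Retrosynthetic overview**

1. Feature: the carbocycle C14–C16–C18–C25–C30–C31 with its fused γ-lactone (C26, O27, C28) is a dearomatised 5,7-dihydroxy-4,6-dimethylphthalide. C14 and C18 hold C13 and C20, the two ends of the ring B unit C13–C12=C21–C20, and C25 faces C12 across the resulting seven-membered ring.
2. C31–OH ⇐ C31 ketone; C12–C25 ⇐ transannular hydrogen-atom-transfer Giese cyclisation of a bicyclo[4.3.1]decene trione lactone (one bond gives the cyclopentane and the bicyclo[2.2.2]octane).
3. Bicyclo[4.3.1] core ⇐ phthalide bis-phenol + ring A/B bis(allylic) bromide by two C-alkylations (C14–C13, then C18–C20).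
4. Bromide ⇐ spirolactone ketol (C9 by asymmetric allylation of a β-keto ester, ring A by oxidative lactonisation, C22 by dihydroxylation); phthalide ⇐ atraric acid.
5. Ring order: ring B (bought) → ring A → phthalide lactone → seven-membered ring → cyclopentane and bicyclo[2.2.2]octane together.

Key step: step 21

Remark: locants C1–O32 in the text are those of the atoms in the order of the target SMILES; systematic names of 2–20 keep their own locants.
Remark: in step 1 the (R,R)-ligand is written on the assumption that it delivers the S ester; if it does not, its enantiomer is used.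
Remark: lithium and potassium enolates and phenoxides formed by deprotonation are treated as part of the conditions.

**Ring A/B fragment**

Step 1
Reactants: 1 ethyl 2-oxocyclohexane-1-carboxylate
Product: 2 ethyl (1S)-2-oxo-1-(prop-2-en-1-yl)cyclohexane-1-carboxylate
Conditions: allyl acetate, Pd2(dba)3·CHCl3 (1 mol%), (R,R)-N,N'-bis[2-(diphenylphosphino)benzoyl]cyclohexane-1,2-diamine (3 mol%), N,N,N',N'-tetramethylguanidine, toluene, 0 °C
Reagents that add atoms: allyl acetate, CC(=O)OCC=C
Why: Palladium-catalysed asymmetric allylic alkylation (Tsuji–Trost reaction) of a cyclic β-keto ester, in which the chiral diphosphine pocket around the π-allyl complex selects one face of the enolate and sets the quaternary centre C9 as S.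

Step 2
Reactants: 2 ethyl (1S)-2-oxo-1-(prop-2-en-1-yl)cyclohexane-1-carboxylate
Product: 3 ethyl (1S)-1-(prop-2-en-1-yl)-2-{[(trifluoromethyl)sulfonyl]oxy}cyclohex-2-ene-1-carboxylate
Conditions: KN(SiMe3)2, THF, −78 °C; then PhNTf2, −78 → 0 °C
Reagents that add atoms: N-phenylbis(trifluoromethanesulfonimide), O=S(=O)(N(c1ccccc1)S(=O)(=O)C(F)(F)F)C(F)(F)F
Why: Because C9 is quaternary the ketone can enolise only toward C21, and O-sulfonylation of that enolate gives the enol triflate regioselectively.

Step 3
Reactants: 3 ethyl (1S)-1-(prop-2-en-1-yl)-2-{[(trifluoromethyl)sulfonyl]oxy}cyclohex-2-ene-1-carboxylate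
Product: 4 ethyl (1S)-2-methyl-1-(prop-2-en-1-yl)cyclohex-2-ene-1-carboxylate
Conditions: MeZnCl, Pd(PPh3)4 (5 mol%), THF, 50 °C
Reagents that add atoms: methylzinc chloride, C[Zn]Cl
Why: Negishi cross-coupling of the enol triflate with a methylzinc reagent installs the C22 methyl and leaves the ester untouched.

Step 4
Reactants: 4 ethyl (1S)-2-methyl-1-(prop-2-en-1-yl)cyclohex-2-ene-1-carboxylate
Product: 5 2-[(1S)-2-methyl-1-(prop-2-en-1-yl)cyclohex-2-en-1-yl]propan-2-ol
Conditions: MeLi (3.5 equiv), Et2O, −78 → 0 °C
Reagents that add atoms: methyllithium, [Li]C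
Why: Double addition of methyllithium to the ester, the only carbonyl group present, gives the tertiary carbinol that becomes C2 with its two methyl groups.

Step 5
Reactants: 5 2-[(1S)-2-methyl-1-(prop-2-en-1-yl)cyclohex-2-en-1-yl]propan-2-ol
Product: 7 3-[(1S)-1-(2-hydroxypropan-2-yl)-2-methylcyclohex-2-en-1-yl]propan-1-ol, via organoborane 6 (not isolated)
Conditions: 9-BBN (2.5 equiv), THF, 0 °C → rt; then NaOH, H2O2, 0 °C
Reagents that add atoms: hydrogen peroxide, OO
Why: Hydroboration–oxidation with 9-BBN is anti-Markovnikov and discriminates the monosubstituted alkene from the hindered trisubstituted ring alkene.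

Step 6
Reactants: 7 3-[(1S)-1-(2-hydroxypropan-2-yl)-2-methylcyclohex-2-en-1-yl]propan-1-ol
Product: 10 (6S)-1,1,7-trimethyl-2-oxaspiro[5.5]undec-7-en-3-one, via hydroxy aldehyde 8 (not isolated), via lactol 9 (not isolated)
Conditions: TEMPO (20 mol%), PhI(OAc)2 (2.5 equiv), CH2Cl2, rt
Reagents that add atoms: none
Why: Oxidative lactonisation of a 1,5-diol, in which only the primary alcohol is oxidised, the aldehyde is captured by the tertiary hydroxyl as a six-membered lactol, and the lactol is oxidised again to the δ-lactone (ring A).

Step 7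
Reactants: 10 (6S)-1,1,7-trimethyl-2-oxaspiro[5.5]undec-7-en-3-one
Product: 13 (6S)-1,1,7-trimethyl-2-oxaspiro[5.5]undeca-4,7-dien-3-one, via selenide 11 (not isolated), via selenoxide 12 (not isolated)
Conditions: LiN(iPr)2, THF, −78 °C; PhSeBr; then NaIO4, NaHCO3, THF/H2O, 0 °C → rt
Reagents that add atoms: none
Why: α-Selenenylation of the lactone enolate and syn-elimination of the selenoxide, whose only β-hydrogens are on C8, give the endocyclic enoate; periodate is the oxidant so that the trisubstituted alkene is not epoxidised.

Step 8
Reactants: 13 (6S)-1,1,7-trimethyl-2-oxaspiro[5.5]undeca-4,7-dien-3-one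
Product: 14 (6S,7S,8R)-7,8-dihydroxy-1,1,7-trimethyl-2-oxaspiro[5.5]undec-4-en-3-one
Conditions: OsO4 (5 mol%), N-methylmorpholine N-oxide, acetone/H2O, rt
Reagents that add atoms: osmium tetroxide, O=[Os](=O)(=O)=O; N-methylmorpholine N-oxide, C[N+]1([O-])CCOCC1
Why: Upjohn dihydroxylation, in which OsO4 prefers the electron-rich trisubstituted alkene to the conjugated lactone alkene and approaches anti to the CMe2–O arm at C9 (pseudoaxial to avoid allylic 1,2-strain with the vinylic methyl), so that the C22 oxygen ends up trans to C2 and cis to C8 (C22 set; the C21 centre is removed in step 9).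

Step 9
Reactants: 14 (6S,7S,8R)-7,8-dihydroxy-1,1,7-trimethyl-2-oxaspiro[5.5]undec-4-en-3-one
Product: 15 (6S,7S)-7-hydroxy-1,1,7-trimethyl-2-oxaspiro[5.5]undec-4-ene-3,8-dione
Conditions: IBX, DMSO, rt
Reagents that add atoms: none
Why: IBX oxidises the secondary alcohol of the secondary/tertiary 1,2-diol to the ketone without glycol cleavage.

Step 10
Reactants: 15 (6S,7S)-7-hydroxy-1,1,7-trimethyl-2-oxaspiro[5.5]undec-4-ene-3,8-dione
Product: 16 1,1,7-trimethyl-7-[(triethylsilyl)oxy]-2-oxaspiro[5.5]undec-4-ene-3,8-dione (configuration as in 15)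
Conditions: Et3SiOTf, 2,6-lutidine, CH2Cl2, −20 → 0 °C
Reagents that add atoms: triethylsilyl trifluoromethanesulfonate, CC[Si](CC)(CC)OS(=O)(=O)C(F)(F)F
Why: Silylation of the hindered tertiary alcohol with a silyl triflate; the ether blocks an α-ketol shift and, later, closure of the alkoxide onto the C13 bromide.

Step 11
Reactants: 16 1,1,7-trimethyl-7-[(triethylsilyl)oxy]-2-oxaspiro[5.5]undec-4-ene-3,8-dione
Product: 18 1,1,7-trimethyl-9-methylidene-7-[(triethylsilyl)oxy]-2-oxaspiro[5.5]undec-4-ene-3,8-dione (configuration as in 15), via Mannich base 17 (not isolated)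
Conditions: (CH2O)n, iPr2NH2+ CF3CO2− (1 equiv), THF, reflux
Reagents that add atoms: formaldehyde (as paraformaldehyde), C=O
Why: Mannich-type α-methylenation, in which the ketone can enolise only toward C12, the iminium ion from formaldehyde and the ammonium salt is trapped there, and the amine is lost by elimination.

Step 12
Reactants: 18 1,1,7-trimethyl-9-methylidene-7-[(triethylsilyl)oxy]-2-oxaspiro[5.5]undec-4-ene-3,8-dione
Product: 19 1,1,7-trimethyl-8,9-dimethylidene-7-[(triethylsilyl)oxy]-2-oxaspiro[5.5]undec-4-en-3-one (configuration as in 15)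
Conditions: Zn, CH2Br2, TiCl4, THF/CH2Cl2, 0 °C → rt
Reagents that add atoms: dibromomethane, BrCBr
Why: Takai–Lombardo methylenation is non-basic, tolerates the lactone and suits hindered enolisable enones, giving the s-cis-locked 1,2-dimethylene diene.

Step 13
Reactants: 19 1,1,7-trimethyl-8,9-dimethylidene-7-[(triethylsilyl)oxy]-2-oxaspiro[5.5]undec-4-en-3-one
Product: 20 8,9-bis(bromomethyl)-1,1,7-trimethyl-7-[(triethylsilyl)oxy]-2-oxaspiro[5.5]undeca-4,8-dien-3-one (configuration as in 15)
Conditions: Br2 (1.0 equiv), CH2Cl2, −78 °C
Reagents that add atoms: bromine, BrBr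
Why: Electrophilic 1,4-addition of bromine to the exocyclic diene gives the bis(allylic) bromide with the tetrasubstituted C12=C21 alkene, the conjugated lactone alkene being too electron-poor to react.

**Phthalide fragment**

Step 14
Reactants: 21 atraric acid (methyl 2,4-dihydroxy-3,6-dimethylbenzoate)
Product: 22 methyl 5-formyl-2,4-dihydroxy-3,6-dimethylbenzoate
Conditions: Cl2CHOMe, TiCl4, CH2Cl2, 0 °C; then aq. HCl
Reagents that add atoms: dichloromethyl methyl ether, COC(Cl)Cl; water, O
Why: Rieche formylation (electrophilic aromatic substitution) at the only free ring position, which is ortho and para to the two hydroxyl groups.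

Step 15
Reactants: 22 methyl 5-formyl-2,4-dihydroxy-3,6-dimethylbenzoate
Product: 23 methyl 2,4-dihydroxy-3,5,6-trimethylbenzoate
Conditions: H2 (3 atm), Pd/C, AcOH, HCl (cat.), 50 °C
Reagents that add atoms: none
Why: Hydrogenolysis of the electron-rich ortho-hydroxybenzaldehyde through the benzylic alcohol converts the formyl group into the methyl group that becomes C19.

Step 16
Reactants: 23 methyl 2,4-dihydroxy-3,5,6-trimethylbenzoate
Product: 24 methyl 2,4-dimethoxy-3,5,6-trimethylbenzoate
Conditions: MeI, K2CO3, DMF, 50 °C
Reagents that add atoms: iodomethane, CI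
Why: Williamson O-methylation masks both phenols for the benzylic metalation.

Step 17
Reactants: 24 methyl 2,4-dimethoxy-3,5,6-trimethylbenzoate
Product: 25 5,7-dimethoxy-4,6-dimethyl-2-benzofuran-1(3H)-one
Conditions: LiN(iPr)2, THF, −78 °C; then 2-(phenylsulfonyl)-3-phenyloxaziridine, −78 → 0 °C
Reagents that add atoms: 2-(phenylsulfonyl)-3-phenyloxaziridine, O=S(=O)(c1ccccc1)N1OC1c1ccccc1
Why: Lateral lithiation, in which only the methyl ortho to the ester is acidified, the benzylic anion is hydroxylated by the N-sulfonyloxaziridine, and the alkoxide closes on the ester to give the phthalide.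

Step 18
Reactants: 25 5,7-dimethoxy-4,6-dimethyl-2-benzofuran-1(3H)-one
Product: 26 5,7-dihydroxy-4,6-dimethyl-2-benzofuran-1(3H)-one
Conditions: BBr3, CH2Cl2, −78 → 0 °C; then MeOH, H2O
Reagents that add atoms: none
Why: Lewis-acid cleavage of the two aryl methyl ethers with BBr3, the lactone being retained.

**Union, key step and end game**

Step 19
Reactants: 26 5,7-dihydroxy-4,6-dimethyl-2-benzofuran-1(3H)-one; 20 8,9-bis(bromomethyl)-1,1,7-trimethyl-7-[(triethylsilyl)oxy]-2-oxaspiro[5.5]undeca-4,8-dien-3-one
Product: 28 O24-triethylsilyl ether of the bicyclo[4.3.1]decene trione lactone 29, via monoalkylated bromide 27 (not isolated)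
Conditions: 26, LiOtBu (2.2 equiv), toluene, 0 °C; then 20, rt → 50 °C, 0.02 M
Reagents that add atoms: none
Why: Alkylative dearomatisation–annulation, in which the dilithium phenoxide is C-alkylated in the non-polar medium at C14 (the carbon between the two oxygens) by the less hindered C13 bromide, and the resulting vinylogous enolate closes onto the C20 bromide at methyl-bearing C18 instead of acyl-bearing C30; C18 must form cis to C13 across the bridge, whereas C14 is set with no bias expected from the remote C9/C22 centres, so 28 should form together with its C14,C18-diastereomer, which is removed by chromatography.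

Step 20
Reactants: 28 O24-triethylsilyl ether of 29
Product: 29 bicyclo[4.3.1]decene trione lactone fused to ring B (free C22 hydroxyl)
Conditions: HF·pyridine, pyridine, THF, 0 °C → rt
Reagents that add atoms: none
Why: Fluoride cleavage of the tertiary silyl ether under pyridine-buffered conditions that spare the allylic tertiary alcohol and the β-dicarbonyl system.

Step 21
Reactants: 29 bicyclo[4.3.1]decene trione lactone fused to ring B
Product: 30 31-oxo compound (the target with a ketone at C31)
Conditions: Fe(acac)3 (30 mol%), PhSiH3 (2.5 equiv, slow addition), EtOH, 60 °C, 5 mM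
Reagents that add atoms: none
Why: Proposed new method: PhSiH3 and ethanol turn Fe(acac)3 (trivalent iron) into an iron hydride that transfers a hydrogen atom to the electron-rich tetrasubstituted C12=C21 alkene, reversibly at either carbon; only the tertiary C12 radical has an acceptor in reach, it adds to C25, the β-carbon of the alkylidene β-keto lactone, and the C30 radical is reduced by divalent iron to the enolate and protonated by ethanol. The closest known reaction type is the iron-hydride-initiated radical conjugate addition of alkenes to enones and its intramolecular variants that form quaternary centres; new here are the transannular setting and the fully substituted acceptor carbon, which should be tolerated because a tertiary radical adds to a doubly activated alkene through an early transition state and the folded bicycle holds the two carbons close. The one new bond closes the cyclopentane C12–C21–C20–C18–C25 in a 5-exo-trig mode and, through C13–C14, the two six-membered rings of the bicyclo[2.2.2]octane (6-exo by way of C16–C18, 6-endo by way of C31–C30). C12 and C25 can bond only on the face of ring B that carries the enone bridge (the face of the C22 hydroxyl), which fixes both quaternary centres; C21 takes its hydrogen on the opposite, exposed face, giving the cis ring B/cyclopentane fusion with H21 cis to C13, since hydrogen on the inner face would lead to a strained trans-fused closure and that radical reverts; C30 is a β-keto lactone centre that equilibrates through the enol and is fixed in step 22. The step needs hydrogen-atom transfer at the unactivated alkene and not at the two electron-poor alkenes (secured by the polarity of the metal hydride) and cyclisation faster than reduction of the C12 radical (secured by a low silane concentration and the proximity of C25); the ring A enoate is not a competing acceptor because attack at C8 would build a norbornane.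

Step 22
Reactants: 30 31-oxo compound
Product: 31 CNP0360620.2 (target)
Conditions: NaBH4, CeCl3·7H2O, MeOH/CH2Cl2, −78 °C
Reagents that add atoms: none
Why: Luche reduction, in which the C31 ketone (one quaternary neighbour, activated as β-keto lactone) reacts before the C16 ketone (two quaternary neighbours) and without conjugate reduction of ring A; hydride is expected to add anti to the C30–C28 bond, from the C13 side, placing the hydroxyl cis to the lactone carbonyl carbon and syn to C16 and fixing C30 with its hydrogen on the C13 side.

**Compound list**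

1 | ethyl 2-oxocyclohexane-1-carboxylate | CCOC(=O)C1CCCCC1=O | starting material
2 | ethyl (1S)-2-oxo-1-(prop-2-en-1-yl)cyclohexane-1-carboxylate | C=CC[C@@]1(C(=O)OCC)CCCCC1=O | intermediate
3 | ethyl (1S)-1-(prop-2-en-1-yl)-2-{[(trifluoromethyl)sulfonyl]oxy}cyclohex-2-ene-1-carboxylate | C=CC[C@@]1(C(=O)OCC)CCCC=C1OS(=O)(=O)C(F)(F)F | intermediate
4 | ethyl (1S)-2-methyl-1-(prop-2-en-1-yl)cyclohex-2-ene-1-carboxylate | C=CC[C@@]1(C(=O)OCC)CCCC=C1C | intermediate
5 | 2-[(1S)-2-methyl-1-(prop-2-en-1-yl)cyclohex-2-en-1-yl]propan-2-ol | C=CC[C@@]1(C(C)(C)O)CCCC=C1C | intermediate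
6 | organoborane: 5 with 9-borabicyclo[3.3.1]nonan-9-yl on the terminal carbon of the former allyl group | B1(CCC[C@@]2(C(C)(C)O)CCCC=C2C)C3CCCC1CCC3 | intermediate (not isolated)
7 | 3-[(1S)-1-(2-hydroxypropan-2-yl)-2-methylcyclohex-2-en-1-yl]propan-1-ol | OCCC[C@@]1(C(C)(C)O)CCCC=C1C | intermediate
8 | 3-[(1S)-1-(2-hydroxypropan-2-yl)-2-methylcyclohex-2-en-1-yl]propanal | O=CCC[C@@]1(C(C)(C)O)CCCC=C1C | intermediate (not isolated)
9 | (6S)-1,1,7-trimethyl-2-oxaspiro[5.5]undec-7-en-3-ol (both anomers) | CC1(C)OC(O)CC[C@]12CCCC=C2C | intermediate (not isolated)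
10 | (6S)-1,1,7-trimethyl-2-oxaspiro[5.5]undec-7-en-3-one | CC1(C)OC(=O)CC[C@]12CCCC=C2C | intermediate
11 | 4-(phenylselanyl) derivative of 10 (both C4 epimers) | CC1(C)OC(=O)C([Se]c3ccccc3)C[C@]12CCCC=C2C | intermediate (not isolated)
12 | selenoxide of 11 | CC1(C)OC(=O)C([Se](=O)c3ccccc3)C[C@]12CCCC=C2C | intermediate (not isolated)
13 | (6S)-1,1,7-trimethyl-2-oxaspiro[5.5]undeca-4,7-dien-3-one | CC1(C)OC(=O)C=C[C@]12CCCC=C2C | intermediate
14 | (6S,7S,8R)-7,8-dihydroxy-1,1,7-trimethyl-2-oxaspiro[5.5]undec-4-en-3-one (cis-diol, both oxygens trans to the CMe2–O arm) | CC1(C)OC(=O)C=C[C@]12CCC[C@@H](O)[C@@]2(C)O | intermediate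
15 | (6S,7S)-7-hydroxy-1,1,7-trimethyl-2-oxaspiro[5.5]undec-4-ene-3,8-dione | CC1(C)OC(=O)C=C[C@]12CCCC(=O)[C@@]2(C)O | intermediate
16 | 1,1,7-trimethyl-7-[(triethylsilyl)oxy]-2-oxaspiro[5.5]undec-4-ene-3,8-dione (configuration as in 15) | CC1(C)OC(=O)C=C[C@]12CCCC(=O)[C@@]2(C)O[Si](CC)(CC)CC | intermediate
17 | Mannich base: 16 with CH2N(iPr)2 on the ring CH2 next to the ketone (C12; both epimers) | CC1(C)OC(=O)C=C[C@]12CCC(CN(C(C)C)C(C)C)C(=O)[C@@]2(C)O[Si](CC)(CC)CC | intermediate (not isolated)
18 | 1,1,7-trimethyl-9-methylidene-7-[(triethylsilyl)oxy]-2-oxaspiro[5.5]undec-4-ene-3,8-dione (configuration as in 15) | CC1(C)OC(=O)C=C[C@]12CCC(=C)C(=O)[C@@]2(C)O[Si](CC)(CC)CC | intermediate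
19 | 1,1,7-trimethyl-8,9-dimethylidene-7-[(triethylsilyl)oxy]-2-oxaspiro[5.5]undec-4-en-3-one (configuration as in 15) | CC1(C)OC(=O)C=C[C@]12CCC(=C)C(=C)[C@@]2(C)O[Si](CC)(CC)CC | intermediate
20 | 8,9-bis(bromomethyl)-1,1,7-trimethyl-7-[(triethylsilyl)oxy]-2-oxaspiro[5.5]undeca-4,8-dien-3-one (configuration as in 15) | CC1(C)OC(=O)C=C[C@]12CCC(CBr)=C(CBr)[C@@]2(C)O[Si](CC)(CC)CC | intermediate
21 | atraric acid (methyl 2,4-dihydroxy-3,6-dimethylbenzoate) | COC(=O)c1c(C)cc(O)c(C)c1O | starting material
22 | methyl 5-formyl-2,4-dihydroxy-3,6-dimethylbenzoate | COC(=O)c1c(C)c(C=O)c(O)c(C)c1O | intermediate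
23 | methyl 2,4-dihydroxy-3,5,6-trimethylbenzoate | COC(=O)c1c(C)c(C)c(O)c(C)c1O | intermediate
24 | methyl 2,4-dimethoxy-3,5,6-trimethylbenzoate | COC(=O)c1c(C)c(C)c(OC)c(C)c1OC | intermediate
25 | 5,7-dimethoxy-4,6-dimethyl-2-benzofuran-1(3H)-one | O=C1OCc2c(C)c(OC)c(C)c(OC)c12 | intermediate
26 | 5,7-dihydroxy-4,6-dimethyl-2-benzofuran-1(3H)-one | O=C1OCc2c(C)c(O)c(C)c(O)c12 | intermediate
27 | C14-monoalkylated phthalide: 20 with the C13 bromide replaced by C14 of dearomatised 26 (C16 ketone, C18=C25, C30=C31 enol), C20 bromide intact; the C14 epimer leading to 28 is drawn and forms together with its C14 epimer | CC1(C)OC(=O)C=C[C@]12CCC(C[C@]3(C)C(=O)C(C)=C4COC(=O)C4=C3O)=C(CBr)[C@@]2(C)O[Si](CC)(CC)CC | intermediate (not isolated)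
28 | O24-triethylsilyl ether of 29 | CC1(C)OC(=O)C=C[C@]12CCC3=C(C[C@@](C)(C(=O)[C@@]4(C)C3)C5=C(C(=O)OC5)C4=O)[C@@]2(C)O[Si](CC)(CC)CC | intermediate
29 | bicyclo[4.3.1]decene trione lactone fused to ring B: the C12=C21 alkene of the ring A/B spirolactone carries C13 (bonded to C14) and C20 (bonded to C18); C16 ketone as one-carbon bridge; enone bridge C25=C30–C31(=O) fused to the γ-lactone and lying on the side of the free C22 hydroxyl | CC1(C)OC(=O)C=C[C@]12CCC3=C(C[C@@](C)(C(=O)[C@@]4(C)C3)C5=C(C(=O)OC5)C4=O)[C@@]2(C)O | intermediate
30 | 31-oxo compound: the target with a ketone at C31 (β-keto lactone); H21 cis to C13, H30 on the C13 side | CC1(C)OC(=O)C=C[C@]12CC[C@]13C[C@]4(C)C(=O)[C@](C)(C[C@H]1[C@@]2(C)O)[C@]31COC(=O)[C@H]1C4=O | intermediate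
31 | CNP0360620.2 | CC1(C)OC(=O)C=C[C@]12CC[C@]13C[C@]4(C)C(=O)[C@](C)(C[C@H]1[C@@]2(C)O)[C@]31COC(=O)[C@H]1[C@H]4O | target

**Step count**

Total: 22 steps. Longest linear sequence: 17 steps (steps 1–13, then 19–22); the phthalide branch is 5 steps (14–18).

**Steps most likely to fail**

Step 21 (the proposed new method). The tertiary C12 radical may be quenched by a second hydrogen-atom transfer before it reaches the fully substituted C25, giving plain hydrogenation or isomerisation of the C12=C21 alkene, and the β-keto lactone product may bind the iron and stall turnover. The fallback makes the bond by a polar route and sets out from 29. Me2AlCl (2.2 equiv, CH2Cl2, −78 → 0 °C; the first equivalent masks the C22 hydroxyl as its aluminium alkoxide) activates the alkylidene β-keto lactone as the enophile of a transannular ene reaction, a known Lewis-acid reaction of alkylidene 1,3-dicarbonyl compounds: C12 bonds to C25, a hydrogen passes from C20 to C30 and the alkene moves to C20=C21, giving the C20=C21 cyclopentene F1. Hydrogenation of this trisubstituted alkene by hydrogen-atom transfer (Mn(dpm)3 (trivalent manganese), PhSiH3, tBuOOH, iPrOH, rt) should spare the electron-poor ring A alkene and add the C21 hydrogen from the exposed face; the route is rejoined at 30.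

Step 19. The ambident dienolate may close through oxygen (a seven-membered cyclic enol ether) in place of C18, the first alkylation may take place at the hindered C20 bromide, and the planar phenoxide has no facial bias at C14, so only part of the material can end up as 28. The fallback sets out from 20: both bromides are exchanged for acetate (KOAc, DMF, rt) to give the bis(allylic) acetate F2. Then 26 and F2 are joined with Pd(PPh3)4 (zerovalent palladium) and Cs2CO3 in THF at 50 °C by a double allylic alkylation through π-allylpalladium intermediates, a known dearomative annulation of polyphenols with bis(allylic) electrophiles. In this manifold O-allylation is reversible and the C-allylated bicycle accumulates, and a chiral diphosphine on palladium offers catalyst control of the C14 face. The route is rejoined at 28.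

Step 22. Hydride may be delivered to the C16-side face, or the C30-epimeric keto form may be reduced faster, either of which gives a wrong C30/C31 pair; slow reduction at C16 is a lesser concern. The fallback sets out from 30 and replaces substrate control by reagent control: Corey–Bakshi–Shibata reduction (2-methyl-CBS-oxazaborolidine, the enantiomer matched to the C13 face, catecholborane, toluene, −78 °C) while C30 equilibrates through the enol. It comes back to the route at 31; no new compound is made (F0).

**Further compounds**

F1 | step 21 | C20=C21 cyclopentene: 30 lacking the hydrogens at C20 and C21 (C12–C25 bond formed, H30 present) | CC1(C)OC(=O)C=C[C@]12CC[C@]13C[C@]4(C)C(=O)[C@](C)(C=C1[C@@]2(C)O)[C@]31COC(=O)[C@H]1C4=O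
F2 | step 19 | bis(allylic) acetate: 20 with both bromides replaced by acetoxy | CC1(C)OC(=O)C=C[C@]12CCC(COC(C)=O)=C(COC(C)=O)[C@@]2(C)O[Si](CC)(CC)CC
F0 | step 22 | none | none
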